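**Retrosynthetic overview**
- Feature: in ring A the acyl-bearing carbon C1 is flanked by two hydroxylated carbons, C2 and C6. The carbonyl oxygen on C1 can hold a metal at either position through a five-membered O=C–C1–C2(C6)–metal chelate, so both C–O bonds are made last from C–H bonds.
- Target 11 ⇒ 10 by cleaving the C4–OMe ether of ring A; 10 ⇒ 7 by twofold ketone-directed oxygenation of C2–H and C6–H.
- 7 ⇒ Weinreb amide 3 + 4-methoxyphenylmagnesium bromide 5 (C1–C(=O) bond); 3 ⇒ 11-phenylundecanoic acid 1.
- No ring is formed: ring A is bought as 4-bromoanisole 4 and the terminal phenyl ring (ring B) comes with acid 1; the target has no stereocentre.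

Key step: step 3

Remark: 11-phenylundecanoic acid is taken as a purchasable compound; the target is achiral, so no stereocontrol is needed.

Step 1
Reactants: 1 11-phenylundecanoic acid
Product: 3 N-methoxy-N-methyl-11-phenylundecanamide, via acyl imidazole 2 (not isolated)
Conditions: CDI (1.2 equiv), CH2Cl2, rt; then MeNHOMe·HCl (1.5 equiv), rt
Reagents that add atoms: N,O-dimethylhydroxylamine hydrochloride, CNOC.Cl; 1,1'-carbonyldiimidazole, O=C(n1ccnc1)n1ccnc1 (its imidazole is carried only in 2)
Why: Amide coupling through an acyl imidazole: CDI activates the acid with loss of CO2 and imidazole, and the hydroxylamine, freed from its salt by the imidazole present, displaces imidazole from 2 to give the Weinreb amide.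

Step 2
Reactants: 4 4-bromoanisole; 3 N-methoxy-N-methyl-11-phenylundecanamide
Product: 7 1-(4-methoxyphenyl)-11-phenylundecan-1-one, via 4-methoxyphenylmagnesium bromide 5 (not isolated), via tetrahedral magnesium alkoxide adduct 6 (not isolated)
Conditions: Mg turnings, I2 (cat.), THF, reflux; then 3, THF, 0 °C to rt; 1 M HCl
Reagents that add atoms: magnesium, [Mg] (held only in 5 and 6; none of it stays in 7)
Why: Grignard formation followed by Weinreb ketone synthesis: the chelated adduct 6 holds the tetrahedral carbon until the acid quench, so a second addition is prevented and the ketone is released only on work-up.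

Step 3
Reactants: 7 1-(4-methoxyphenyl)-11-phenylundecan-1-one
Product: 10 1-(2,6-dihydroxy-4-methoxyphenyl)-11-phenylundecan-1-one, via mono(trifluoroacetate) 8 (not isolated), via bis(trifluoroacetate) 9 (not isolated)
Conditions: Pd(OCOCF3)2 (10 mol%), K2S2O8 (5 equiv, in two portions), TFA/TFAA (9:1 v/v), 50 °C; then aq. NaHCO3, MeOH, rt
Reagents that add atoms: trifluoroacetic acid, OC(=O)C(F)(F)F (source of both new ring oxygens and of the ester groups of 8 and 9)
Why: Proposed new method: the ketone oxygen of 7 binds divalent palladium, and concerted metalation–deprotonation at C2 of ring A gives a five-membered palladacycle; persulfate oxidises this to a tetravalent palladium trifluoroacetate, and C–O reductive elimination releases aryl trifluoroacetate 8 and returns divalent palladium. Because TFAA keeps the new oxygen as a non-chelating ester and not as a phenol, the carbonyl stays free to direct the same cycle at C6 to give 9, and mild hydrolysis of both esters on work-up gives 10. The closest known reaction is the palladium- or ruthenium-catalysed, ketone-directed hydroxylation of a single ortho C–H bond of aryl ketones with persulfate or hypervalent iodine oxidants in TFA/TFAA; running it twice on the same ring in one pot is the untested part. No ring of the product is closed and no stereocentre is formed. The selectivity needed is C2 and C6 over C3 and C5 (ortho to OMe) and over the terminal phenyl ring; chelation by the ketone secures it, since C3 and C5 cannot reach a palladacycle and ring B has no directing group. The raised catalyst loading and the excess oxidant are meant to drive the slower second oxidation of the ester-deactivated, twisted ketone 8.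

Step 4
Reactants: 10 1-(2,6-dihydroxy-4-methoxyphenyl)-11-phenylundecan-1-one
Product: 11 1-(2,4,6-trihydroxyphenyl)-11-phenylundecan-1-one (target)
Conditions: BBr3 (5 equiv), CH2Cl2, −78 °C to rt; H2O quench, 0 °C
Reagents that add atoms: none
Why: Lewis-acid cleavage of an aryl methyl ether: boron binds the ether oxygen and bromide removes the methyl group by SN2 displacement, with excess reagent covering what the two phenols and the chelating ketone consume, and the water quench frees the phenols from boron while the alkyl chain and ring B stay untouched.

**Compound list**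
1 | 11-phenylundecanoic acid | OC(=O)CCCCCCCCCCc1ccccc1 | starting material
2 | 1-(1H-imidazol-1-yl)-11-phenylundecan-1-one (acyl imidazole) | O=C(CCCCCCCCCCc1ccccc1)n1ccnc1 | intermediate (not isolated)
3 | N-methoxy-N-methyl-11-phenylundecanamide | CON(C)C(=O)CCCCCCCCCCc1ccccc1 | intermediate
4 | 4-bromoanisole | COc1ccc(Br)cc1 | starting material
5 | 4-methoxyphenylmagnesium bromide | COc1ccc([Mg]Br)cc1 | intermediate (not isolated)
6 | bromomagnesium alkoxide of 1-[methoxy(methyl)amino]-1-(4-methoxyphenyl)-11-phenylundecan-1-ol (racemic, transient) | CON(C)C(O[Mg]Br)(CCCCCCCCCCc1ccccc1)c1ccc(OC)cc1 | intermediate (not isolated)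
7 | 1-(4-methoxyphenyl)-11-phenylundecan-1-one | COc1ccc(C(=O)CCCCCCCCCCc2ccccc2)cc1 | intermediate
8 | 5-methoxy-2-(11-phenylundecanoyl)phenyl trifluoroacetate | COc1ccc(C(=O)CCCCCCCCCCc2ccccc2)c(OC(=O)C(F)(F)F)c1 | intermediate (not isolated)
9 | 5-methoxy-2-(11-phenylundecanoyl)-1,3-phenylene bis(trifluoroacetate) | COc1cc(OC(=O)C(F)(F)F)c(C(=O)CCCCCCCCCCc2ccccc2)c(OC(=O)C(F)(F)F)c1 | intermediate (not isolated)
10 | 1-(2,6-dihydroxy-4-methoxyphenyl)-11-phenylundecan-1-one | COc1cc(O)c(C(=O)CCCCCCCCCCc2ccccc2)c(O)c1 | intermediate
11 | 1-(2,4,6-trihydroxyphenyl)-11-phenylundecan-1-one | O=C(CCCCCCCCCCc1ccccc1)c1c(O)cc(O)cc1O | target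

**Total step count:** 4
**Longest linear sequence:** 4 steps (1 → 3 → 7 → 10 → 11)

**Steps most likely to fail**

Step 3. The catalytic cycle may stop after the first C–O bond, because mono-ester 8 is less electron-rich and its carbonyl is twisted out of the ring plane, which slows the second palladation. Undirected oxidation of the anisole ring, of ring B or of the α-methylene group may also overtake the directed process. The fallback uses known chemistry and buys all three ring oxygens instead of making two of them; it sets out from Weinreb amide 3 and comes back to the route at target 11. 1,3,5-Trimethoxybenzene is lithiated between two methoxy groups (nBuLi, TMEDA, THF, 0 °C) to give 2,4,6-trimethoxyphenyllithium F1. F1 is added to 3 and, after an HCl quench, gives 1-(2,4,6-trimethoxyphenyl)-11-phenylundecan-1-one F2. Excess BBr3 in CH2Cl2 (−78 °C to reflux, water quench) then cleaves all three methyl ethers of F2 to give 11.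

Step 4. Cleavage of the last methyl ether may stay incomplete, because the 2,6-dihydroxy ketone ties up boron as a chelate that leaves solution, and long exposure to the acid may strip the acyl chain from the electron-rich ring. The fallback removes the ether before the ring is oxygenated and carries the C4 oxygen as an ester; it sets out from 7 and comes back at 11. BBr3 in CH2Cl2 demethylates 7, which has no chelating phenols, to 1-(4-hydroxyphenyl)-11-phenylundecan-1-one F3. Dissolved in TFA/TFAA, F3 is converted into 4-(11-phenylundecanoyl)phenyl trifluoroacetate F4. F4 is oxidised in the same flask under the step 3 conditions to 2-(11-phenylundecanoyl)benzene-1,3,5-triyl tris(trifluoroacetate) F5. Work-up with aqueous NaHCO3 and MeOH hydrolyses all three esters of F5 to 11. This variant asks the step 3 chemistry to accept a more electron-poor ring.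

Step 2. Magnesium insertion into the electron-rich aryl bromide may be slow and accompanied by biaryl homocoupling, or addition to the amide may stay incomplete. The fallback uses the arene as the nucleophile in an electrophilic substitution; it sets out from acid 1 and comes back at 7. Oxalyl chloride with catalytic DMF in CH2Cl2 converts 1 into 11-phenylundecanoyl chloride F6. Friedel–Crafts acylation of anisole (in excess) with F6 and AlCl3 in CH2Cl2 at 0 °C gives 7 by para attack; the excess of the far more nucleophilic anisole keeps ring B from being acylated.

**Further compounds**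
F1 | step 3 | 2,4,6-trimethoxyphenyllithium | [Li]c1c(OC)cc(OC)cc1OC
F2 | step 3 | 1-(2,4,6-trimethoxyphenyl)-11-phenylundecan-1-one | COc1cc(OC)c(C(=O)CCCCCCCCCCc2ccccc2)c(OC)c1
F3 | step 4 | 1-(4-hydroxyphenyl)-11-phenylundecan-1-one | O=C(CCCCCCCCCCc1ccccc1)c1ccc(O)cc1
F4 | step 4 | 4-(11-phenylundecanoyl)phenyl trifluoroacetate | O=C(CCCCCCCCCCc1ccccc1)c1ccc(OC(=O)C(F)(F)F)cc1
F5 | step 4 | 2-(11-phenylundecanoyl)benzene-1,3,5-triyl tris(trifluoroacetate) | O=C(CCCCCCCCCCc1ccccc1)c1c(OC(=O)C(F)(F)F)cc(OC(=O)C(F)(F)F)cc1OC(=O)C(F)(F)F
F6 | step 2 | 11-phenylundecanoyl chloride | O=C(Cl)CCCCCCCCCCc1ccccc1
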